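**Retrosynthetic overview**
1. Target 9 is cut at the ArCH2–Ar bridge: an ortho-quinone methide from the Mannich base of benzophenone 6 is trapped by ring A of benzophenone 5.
2. 6 comes from 5 by cleaving only the methoxy group ortho to the ketone on ring B, so one benzophenone serves both halves.
3. Key disconnection of 5 at the ketone–ring B bond: the formyl carbon of unprotected aldehyde 2 is used as an acyl anion equivalent (aroyl–palladium by formyl C–H cleavage) and joined to the electrophilic C–I carbon of iodide 4.
4. 2 comes from 2,4,6-trihydroxybenzaldehyde 1 by 4-O-methylation; 4 comes from 3-methoxy-5-methylphenol 3 by para-iodination.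
5. No ring is built: all four benzene rings are bought (ring A = the 2,6-dihydroxy-4-methoxyphenyl ring, from 1; ring B = the methyl-bearing ring, from 3). Assembly order is A–CO–B, then A–CH2–A.

Assumption: the target has no stereocentre and no configurationally stable axis, so it is achiral and "single enantiomer" calls for no stereocontrol.

**Step 1**
Reactants: 1 2,4,6-trihydroxybenzaldehyde
Product: 2 2,6-dihydroxy-4-methoxybenzaldehyde
Conditions: Me2SO4 (1.0 equiv), K2CO3 (1.0 equiv), acetone, rt
Reagents that add atoms: dimethyl sulfate, COS(=O)(=O)OC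
Why: Williamson-type O-methylation in which the 4-OH, para to the formyl group and the most acidic non-chelated phenol, is alkylated first, while the two ortho hydroxyls are held back by hydrogen bonding to C=O and by hindrance; no stereocentre.

**Step 2**
Reactants: 3 3-methoxy-5-methylphenol
Product: 4 4-iodo-3-methoxy-5-methylphenol
Conditions: NIS (1.0 equiv), TsOH·H2O (10 mol%), MeCN, 0 °C to rt
Reagents that add atoms: N-iodosuccinimide, O=C1CCC(=O)N1I
Why: Electrophilic aromatic iodination with acid-activated NIS, which is para-selective for free phenols, so iodine enters the position para to OH (between OMe and CH3); no stereocentre.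

**Step 3 (key step)**
Reactants: 2 2,6-dihydroxy-4-methoxybenzaldehyde; 4 4-iodo-3-methoxy-5-methylphenol
Product: 5 (2,6-dihydroxy-4-methoxyphenyl)(4-hydroxy-2-methoxy-6-methylphenyl)methanone
Conditions: PdCl2 (5 mol%), LiCl (20 mol%), Na2CO3 (3 equiv), DMF, 100 °C, N2
Reagents that add atoms: none
Why: Miura-type palladium-catalysed formyl C–H arylation of a salicylaldehyde, in which 4 adds oxidatively to zerovalent palladium, the ortho-phenoxide of 2 binds the arylpalladium (divalent palladium) and directs cleavage of the formyl C–H to a five-membered aroyl(aryl)palladacycle, so the normally electrophilic aldehyde carbon acts as an acyl anion equivalent toward the C–I carbon and reductive elimination gives the ketone; no stereocentre.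

**Step 4**
Reactants: 5 (2,6-dihydroxy-4-methoxyphenyl)(4-hydroxy-2-methoxy-6-methylphenyl)methanone
Product: 6 (2,4-dihydroxy-6-methylphenyl)(2,6-dihydroxy-4-methoxyphenyl)methanone
Conditions: BCl3 (1 M in CH2Cl2, 5 equiv), CH2Cl2, −78 to 0 °C; then H2O
Reagents that add atoms: none
Why: Chelation-directed Lewis-acid ether cleavage, in which boron held on the carbonyl oxygen and the ring A phenoxides reaches only the neighbouring 2'-OMe of ring B, whose methyl is lost as MeCl, while the remote 4-OMe of ring A has no adjacent donor and survives at 0 °C; no stereocentre.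

**Step 5**
Reactants: 6 (2,4-dihydroxy-6-methylphenyl)(2,6-dihydroxy-4-methoxyphenyl)methanone; 5 (2,6-dihydroxy-4-methoxyphenyl)(4-hydroxy-2-methoxy-6-methylphenyl)methanone
Product: 9 {3-[[3-(2,4-dihydroxy-6-methylbenzoyl)-2,4-dihydroxy-6-methoxyphenyl]methyl]-2,6-dihydroxy-4-methoxyphenyl}(4-hydroxy-2-methoxy-6-methylphenyl)methanone, via Mannich base 7 (not isolated), via ortho-quinone methide 8 (not isolated)
Conditions: 6 (1.0 equiv), Eschenmoser's salt (1.0 equiv), Et3N (1.0 equiv), MeCN, 0 °C to rt; then 5 (2.0 equiv), 1,4-dioxane, 95 °C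
Reagents that add atoms: Eschenmoser's salt (N,N-dimethylmethylideneammonium iodide), C=[N+](C)C.[I-]
Why: Mannich aminomethylation at the free position of the three-oxygen ring A of 6, then thermal loss of Me2NH to ortho-quinone methide 8 and Friedel–Crafts-type conjugate addition by the equivalent ring A carbon of 5 (between OH and OMe), so that activating only one partner enforces the unsymmetrical A–CH2–A link; no stereocentre.

**Compound list**
1 | 2,4,6-trihydroxybenzaldehyde | O=Cc1c(O)cc(O)cc1O | starting material
2 | 2,6-dihydroxy-4-methoxybenzaldehyde | COc1cc(O)c(C=O)c(O)c1 | intermediate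
3 | 3-methoxy-5-methylphenol (orcinol monomethyl ether) | COc1cc(C)cc(O)c1 | starting material
4 | 4-iodo-3-methoxy-5-methylphenol | COc1cc(O)cc(C)c1I | intermediate
5 | (2,6-dihydroxy-4-methoxyphenyl)(4-hydroxy-2-methoxy-6-methylphenyl)methanone | COc1cc(O)c(C(=O)c2c(C)cc(O)cc2OC)c(O)c1 | intermediate
6 | (2,4-dihydroxy-6-methylphenyl)(2,6-dihydroxy-4-methoxyphenyl)methanone | COc1cc(O)c(C(=O)c2c(C)cc(O)cc2O)c(O)c1 | intermediate
7 | Mannich base (not isolated): {3-[(dimethylamino)methyl]-2,6-dihydroxy-4-methoxyphenyl}(2,4-dihydroxy-6-methylphenyl)methanone | COc1cc(O)c(C(=O)c2c(C)cc(O)cc2O)c(O)c1CN(C)C | intermediate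
8 | ortho-quinone methide (not isolated): 2-(2,4-dihydroxy-6-methylbenzoyl)-3-hydroxy-5-methoxy-6-methylidenecyclohexa-2,4-dien-1-one | C=C1C(OC)=CC(O)=C(C(=O)c2c(C)cc(O)cc2O)C1=O | intermediate
9 | {3-[[3-(2,4-dihydroxy-6-methylbenzoyl)-2,4-dihydroxy-6-methoxyphenyl]methyl]-2,6-dihydroxy-4-methoxyphenyl}(4-hydroxy-2-methoxy-6-methylphenyl)methanone (CNP0596095.0, achiral) | COc1cc(O)c(C(=O)c2c(C)cc(O)cc2O)c(O)c1Cc1c(OC)cc(O)c(C(=O)c2c(C)cc(O)cc2OC)c1O | target

**Totals**
Total step count: 5. Longest linear sequence: 4 steps (1 → 2 → 5 → 6 → 9, or equally 3 → 4 → 5 → 6 → 9).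

**Three steps most likely to fail**

Step 3 (the C–H coupling has to deliver a tetra-ortho-substituted ketone from a hindered, electron-rich, phenol-bearing iodide; oxidative addition may stall or 2 may lose its formyl group). The fallback sets out from 2 and 4 and comes back at 5. It makes the same bond by aryl-anion addition and oxidation. Compound 2 is benzylated (BnBr, K2CO3, DMF) to 2,6-bis(benzyloxy)-4-methoxybenzaldehyde F1. Compound 4 is benzylated the same way to 1-(benzyloxy)-4-iodo-3-methoxy-5-methylbenzene F2. Iodine–lithium exchange on F2 (t-BuLi, THF, −78 °C) and addition to F1 gives racemic [2,6-bis(benzyloxy)-4-methoxyphenyl][4-(benzyloxy)-2-methoxy-6-methylphenyl]methanol F3. Dess–Martin oxidation gives [2,6-bis(benzyloxy)-4-methoxyphenyl][4-(benzyloxy)-2-methoxy-6-methylphenyl]methanone F4, and hydrogenolysis (H2, Pd/C, EtOAc) returns 5.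

Step 4 (with the carbonyl already chelated by ring A, BCl3 may react slowly at the 2'-OMe or start to attack the 4-OMe). The fallback sets out from 2 and comes back at 6. It builds 6 with its ring B oxygens masked as benzyl ethers instead of demethylating 5. Purchased orcinol (5-methylbenzene-1,3-diol) is dibenzylated (BnBr, K2CO3, DMF) to 1,3-bis(benzyloxy)-5-methylbenzene F5. Iodination (NIS, MeCN) between OBn and CH3 gives 1,5-bis(benzyloxy)-2-iodo-3-methylbenzene F6. Coupling of F6 with 2 under the step 3 conditions gives [2,4-bis(benzyloxy)-6-methylphenyl](2,6-dihydroxy-4-methoxyphenyl)methanone F7, and hydrogenolysis (H2, Pd/C, EtOAc) gives 6.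

Step 5 (bis-aminomethylation of 6, attack on the resorcinol-type ring B, or self-condensation and scrambling of the quinone methide to symmetrical dimers). The fallback sets out from 5 and 6 and comes back at 9. The stepwise activation is dropped for a direct three-component condensation: equimolar 5 and 6 are stirred with aqueous formaldehyde (0.5 equiv per phenol) and catalytic NaOH in MeOH/H2O at rt. Target 9, statistically the major dimer, is separated from the two symmetrical dimers by reversed-phase preparative HPLC, and unreacted monomers are recycled. No new isolated compound is involved.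

**Further compounds**
F1 | step 3 | 2,6-bis(benzyloxy)-4-methoxybenzaldehyde | COc1cc(OCc2ccccc2)c(C=O)c(OCc2ccccc2)c1
F2 | step 3 | 1-(benzyloxy)-4-iodo-3-methoxy-5-methylbenzene | COc1cc(OCc2ccccc2)cc(C)c1I
F3 | step 3 | racemic [2,6-bis(benzyloxy)-4-methoxyphenyl][4-(benzyloxy)-2-methoxy-6-methylphenyl]methanol | COc1cc(OCc2ccccc2)c(C(O)c2c(C)cc(OCc3ccccc3)cc2OC)c(OCc2ccccc2)c1
F4 | step 3 | [2,6-bis(benzyloxy)-4-methoxyphenyl][4-(benzyloxy)-2-methoxy-6-methylphenyl]methanone | COc1cc(OCc2ccccc2)c(C(=O)c2c(C)cc(OCc3ccccc3)cc2OC)c(OCc2ccccc2)c1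
F5 | step 4 | 1,3-bis(benzyloxy)-5-methylbenzene | Cc1cc(OCc2ccccc2)cc(OCc2ccccc2)c1
F6 | step 4 | 1,5-bis(benzyloxy)-2-iodo-3-methylbenzene | Cc1cc(OCc2ccccc2)cc(OCc2ccccc2)c1I
F7 | step 4 | [2,4-bis(benzyloxy)-6-methylphenyl](2,6-dihydroxy-4-methoxyphenyl)methanone | COc1cc(O)c(C(=O)c2c(C)cc(OCc3ccccc3)cc2OCc2ccccc2)c(O)c1
F0 | step 5 | none | none
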